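**Retrosynthetic overview**

1. Target 18 ⇐ enone 16: C10–Br and C8–OH come last, by conjugate hydrobromination and ketone reduction. 16 ⇐ 15 by hydroxyl-directed bromochlorination of the ring A olefin.
2. 15 ⇐ acyclic tetraene 13: both carbocycles are closed in one double ring-closing metathesis in the same flask (ring A cyclohexene first, ring B cyclopentenone second).
3. 13 ⇐ β-keto Weinreb amide 11: chelation-controlled allylation sets C6 against C7, then a vinyl Grignard makes the enone.
4. 11 ⇐ ester 8 by a dianion Carroll rearrangement that joins the two quaternary carbons C7–C11 and relays chirality from an (S)-allylic carbinol.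
5. 8 ⇐ mesityl oxide 1 (CBS reduction), dioxinone 3, methallyl chloride 6 and MeI.

Assumption: step 1 gives 2 in at least 95% ee; atom labels used below are ring A = C1–C6 (C6 carbinol, C2 CHBr, C3 CClMe) and ring B = C7–C11 (C7 quaternary with methyl, C8 CHOH, C10 CHBr, C11 CMe2).

**Step 1**
Reactants: 1 mesityl oxide (4-methylpent-3-en-2-one)
Product: 2 (S)-4-methylpent-3-en-2-ol
Conditions: (R)-2-methyl-CBS-oxazaborolidine (10 mol%), catecholborane (1.5 equiv), toluene, −78 °C; MeOH quench, aq NaOH wash
Reagents that add atoms: none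
Why: Corey–Bakshi–Shibata reduction, in which the alkenyl group acts as the large and methyl as the small ketone substituent, so the (R)-oxazaborolidine–borane complex delivers hydride to the face that gives the (S)-carbinol.

**Step 2**
Reactants: 2 (S)-4-methylpent-3-en-2-ol; 3 2,2,6-trimethyl-4H-1,3-dioxin-4-one
Product: 5 (S)-4-methylpent-3-en-2-yl 3-oxobutanoate, via acetylketene 4 (not isolated)
Conditions: toluene, 110 °C, 1 h, acetone distilled off
Reagents that add atoms: none
Why: Acetoacetylation, in which 3 loses acetone by thermal retro-[4+2] and the acetylketene acylates the alcohol under neutral conditions, leaving the carbinol center untouched.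

**Step 3**
Reactants: 5 (S)-4-methylpent-3-en-2-yl 3-oxobutanoate; 6 3-chloro-2-methylprop-1-ene
Product: 8 (S)-4-methylpent-3-en-2-yl (2RS)-2,6-dimethyl-3-oxohept-6-enoate, via keto ester 7 (not isolated)
Conditions: NaH (1.1 equiv), THF, 0 °C; n-BuLi (1.05 equiv), 0 °C; 6, 0 °C → rt; MeI (1.3 equiv), rt
Reagents that add atoms: iodomethane, CI
Why: Dianion (Weiler) alkylation, in which the terminal carbanion is alkylated by the allylic chloride and the remaining β-keto ester enolate is then C-methylated; the new α-center is a mixture that is re-formed in step 4.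

**Step 4**
Reactants: 8 (S)-4-methylpent-3-en-2-yl (2RS)-2,6-dimethyl-3-oxohept-6-enoate
Product: 11 (2R,4E)-N-methoxy-N,2,3,3-tetramethyl-2-(4-methylpent-4-enoyl)hex-4-enamide, via keto acid 9 (not isolated), via acid chloride 10 (not isolated)
Conditions: LiN(i-Pr)2 (2.2 equiv), THF, −78 → 50 °C; 1 M HCl, 0 °C; (COCl)2, cat. DMF, CH2Cl2, 0 °C; MeNHOMe·HCl, pyridine, 0 °C → rt
Reagents that add atoms: N,O-dimethylhydroxylamine hydrochloride, CNOC.Cl
Why: Dianion Carroll rearrangement ([3,3]-sigmatropic, chair), in which the lithium-chelated enolate holds the ketone arm trans to the ester oxygen and allylic 1,3-strain keeps the carbinol methyl pseudo-equatorial, so the (S)-carbinol is relayed to (R)-C7 as the C7–C11 bond and the (E)-propenyl group form, and the labile β-keto acid is fixed at once as its Weinreb amide by acid chloride amidation.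

**Step 5**
Reactants: 11 (2R,4E)-N-methoxy-N,2,3,3-tetramethyl-2-(4-methylpent-4-enoyl)hex-4-enamide
Product: 12 (2R,4E)-2-[(4R)-4-hydroxy-7-methylocta-1,7-dien-4-yl]-N-methoxy-N,2,3,3-tetramethylhex-4-enamide
Conditions: allyl bromide, Zn dust, THF, 0 °C → rt; H2O
Reagents that add atoms: allyl bromide, C=CCBr
Why: Barbier allylation with allylzinc bromide under Cram-chelate control (the Felkin–Anh model gives the same sense), in which zinc bridges the ketone and amide oxygens and the allyl group enters C6 from the face of the C7 methyl, anti to the tert-alkyl group, setting (R)-C6 and fixing which arm of ring A will carry the olefin.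

**Step 6**
Reactants: 12 (2R,4E)-2-[(4R)-4-hydroxy-7-methylocta-1,7-dien-4-yl]-N-methoxy-N,2,3,3-tetramethylhex-4-enamide
Product: 13 (4R,6E)-4-[(4R)-4-hydroxy-7-methylocta-1,7-dien-4-yl]-4,5,5-trimethylocta-1,6-dien-3-one
Conditions: CH2=CHMgBr (4 equiv), THF, 0 °C → rt; inverse quench into cold pH 5 buffer
Reagents that add atoms: vinylmagnesium bromide, C=C[Mg]Br
Why: Weinreb ketone synthesis, in which the first equivalent deprotonates the C6 hydroxyl, the Grignard reagent then adds once to the amide because the magnesium-chelated tetrahedral intermediate holds until the quench, and no stereocenter is involved.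

**Step 7**
Reactants: 13 (4R,6E)-4-[(4R)-4-hydroxy-7-methylocta-1,7-dien-4-yl]-4,5,5-trimethylocta-1,6-dien-3-one
Product: 15 (5R)-5-[(1R)-1-hydroxy-4-methylcyclohex-3-en-1-yl]-4,4,5-trimethylcyclopent-2-en-1-one, via cyclohexenyl dienone 14 (not isolated)
Conditions: second-generation Hoveyda–Grubbs catalyst (10 mol%), 1,4-benzoquinone (20 mol%), toluene (0.005 M), 40 °C then 90 °C, argon sparge
Reagents that add atoms: none
Why: Double ring-closing olefin metathesis, in which the allyl-derived ruthenium alkylidene closes ring A onto the electron-rich 1,1-disubstituted olefin at 40 °C while the O–H···O=C hydrogen bond of the β-hydroxy enone holds the electron-poor enone olefin away from the C6 arms, and at 90 °C the methylidene loads onto the hindered propenyl group and closes ring B onto the enone; no stereocenter is touched.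

**Step 8**
Reactants: 15 (5R)-5-[(1R)-1-hydroxy-4-methylcyclohex-3-en-1-yl]-4,4,5-trimethylcyclopent-2-en-1-one
Product: 16 (5R)-5-[(1R,3S,4S)-3-bromo-4-chloro-1-hydroxy-4-methylcyclohexyl]-4,4,5-trimethylcyclopent-2-en-1-one
Conditions: NBS (1.1 equiv), ClTi(Oi-Pr)3 (2 equiv), hexanes–CH2Cl2, −20 °C
Reagents that add atoms: N-bromosuccinimide, O=C1CCC(=O)N1Br; chlorotitanium triisopropoxide, CC(C)O[Ti](Cl)(OC(C)C)OC(C)C
Why: Proposed new method: hydroxyl-directed bromochlorination of a homoallylic tertiary alcohol, in which bromonium formation is reversible on both faces of the ring A olefin but only the bromonium anti to the titanium-bound C6 alkoxide can be opened at the tertiary C3 by chloride delivered from that titanium through a boat-like seven-membered transition state, placing Cl cis to the C6 oxygen and Br trans (anti, Markovnikov addition) while the electron-poor enone is inert to NBS; the closest known reaction type is the titanium-alkoxide-directed bromochlorination of allylic alcohols with NBS and ClTi(Oi-Pr)3.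

**Step 9**
Reactants: 16 (5R)-5-[(1R,3S,4S)-3-bromo-4-chloro-1-hydroxy-4-methylcyclohexyl]-4,4,5-trimethylcyclopent-2-en-1-one
Product: 18 (1R,2S,4S)-4-bromo-2-[(1R,3S,4S)-3-bromo-4-chloro-1-hydroxy-4-methylcyclohexyl]-2,3,3-trimethylcyclopentan-1-ol, via bromo ketone 17 (not isolated)
Conditions: HBr (2 equiv), CH2Cl2, −20 °C, 6 h; then MeOH, CeCl3·7H2O, NaBH4, −78 °C
Reagents that add atoms: hydrogen bromide, Br
Why: Reversible conjugate (Michael-type) addition of HBr puts bromide on C10 and is expected to settle on the cis-1,3 adduct, with bromine and the bulky C7 carbinol substituent both pseudo-equatorial, and the Luche reduction then brings hydride to the C8 ketone from the face anti to that substituent and to the cerium chelate across C6–OH and C8=O, giving the cis C8–OH.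

**Compound list**

1 | mesityl oxide (4-methylpent-3-en-2-one) | CC(=O)C=C(C)C | starting material
2 | (S)-4-methylpent-3-en-2-ol | C[C@H](O)C=C(C)C | intermediate
3 | 2,2,6-trimethyl-4H-1,3-dioxin-4-one | CC1=CC(=O)OC(C)(C)O1 | starting material
4 | acetylketene (but-1-ene-1,3-dione) | CC(=O)C=C=O | intermediate
5 | (S)-4-methylpent-3-en-2-yl 3-oxobutanoate | C[C@H](OC(=O)CC(C)=O)C=C(C)C | intermediate
6 | 3-chloro-2-methylprop-1-ene (methallyl chloride) | CC(=C)CCl | starting material
7 | (S)-4-methylpent-3-en-2-yl 6-methyl-3-oxohept-6-enoate | C[C@H](OC(=O)CC(=O)CCC(C)=C)C=C(C)C | intermediate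
8 | (S)-4-methylpent-3-en-2-yl (2RS)-2,6-dimethyl-3-oxohept-6-enoate | C[C@H](OC(=O)C(C)C(=O)CCC(C)=C)C=C(C)C | intermediate
9 | (2R,4E)-2,3,3-trimethyl-2-(4-methylpent-4-enoyl)hex-4-enoic acid | C=C(C)CCC(=O)[C@](C)(C(=O)O)C(C)(C)/C=C/C | intermediate
10 | (2R,4E)-2,3,3-trimethyl-2-(4-methylpent-4-enoyl)hex-4-enoyl chloride | C=C(C)CCC(=O)[C@](C)(C(=O)Cl)C(C)(C)/C=C/C | intermediate
11 | (2R,4E)-N-methoxy-N,2,3,3-tetramethyl-2-(4-methylpent-4-enoyl)hex-4-enamide | C=C(C)CCC(=O)[C@](C)(C(=O)N(C)OC)C(C)(C)/C=C/C | intermediate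
12 | (2R,4E)-2-[(4R)-4-hydroxy-7-methylocta-1,7-dien-4-yl]-N-methoxy-N,2,3,3-tetramethylhex-4-enamide | C=C(C)CC[C@@](O)(CC=C)[C@](C)(C(=O)N(C)OC)C(C)(C)/C=C/C | intermediate
13 | (4R,6E)-4-[(4R)-4-hydroxy-7-methylocta-1,7-dien-4-yl]-4,5,5-trimethylocta-1,6-dien-3-one | C=C(C)CC[C@@](O)(CC=C)[C@](C)(C(=O)C=C)C(C)(C)/C=C/C | intermediate
14 | (4R,6E)-4-[(1R)-1-hydroxy-4-methylcyclohex-3-en-1-yl]-4,5,5-trimethylocta-1,6-dien-3-one | C/C=C/C(C)(C)[C@@](C)(C(=O)C=C)[C@@]1(O)CCC(C)=CC1 | intermediate
15 | (5R)-5-[(1R)-1-hydroxy-4-methylcyclohex-3-en-1-yl]-4,4,5-trimethylcyclopent-2-en-1-one | CC1(C)C=CC(=O)[C@@]1(C)[C@@]1(O)CCC(C)=CC1 | intermediate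
16 | (5R)-5-[(1R,3S,4S)-3-bromo-4-chloro-1-hydroxy-4-methylcyclohexyl]-4,4,5-trimethylcyclopent-2-en-1-one | CC1(C)C=CC(=O)[C@@]1(C)[C@@]1(O)CC[C@](C)(Cl)[C@@H](Br)C1 | intermediate
17 | (2R,4S)-4-bromo-2-[(1R,3S,4S)-3-bromo-4-chloro-1-hydroxy-4-methylcyclohexyl]-2,3,3-trimethylcyclopentan-1-one | CC1(C)[C@@H](Br)CC(=O)[C@@]1(C)[C@@]1(O)CC[C@](C)(Cl)[C@@H](Br)C1 | intermediate
18 | (1R,2S,4S)-4-bromo-2-[(1R,3S,4S)-3-bromo-4-chloro-1-hydroxy-4-methylcyclohexyl]-2,3,3-trimethylcyclopentan-1-ol | CC1(C)[C@@H](Br)C[C@@H](O)[C@@]1(C)[C@@]1(O)CC[C@](C)(Cl)[C@@H](Br)C1 | target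

**Step count and risks**

Total step count: 9. Longest linear sequence: 9 steps (1 → 18).

The three steps most likely to fail:

Step 7. The allyl-derived alkylidene may close a six-membered ring onto the enone instead of ring A, or the second closure between the enone and the hindered propenyl group may stall. The fallback closes the rings one at a time and sets out from 12. With the same ruthenium catalyst at 40 °C only ring A can close, because no enone is present yet and the propenyl group is inert at that temperature, giving (2R,4E)-2-[(1R)-1-hydroxy-4-methylcyclohex-3-en-1-yl]-N-methoxy-N,2,3,3-tetramethylhex-4-enamide F1. CH2=CHMgBr then converts the amide into dienone 14, which is isolated this time, and a second metathesis at 90 °C closes ring B to 15. The fallback comes back to the route at 14.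

Step 8. The free C6 hydroxyl may attack the bromonium itself, or chloride may open the other bromonium in the diaxial sense and give the wrong diastereomer. The fallback uses the oxygen attack on purpose and sets out from 15. NBS alone in CH2Cl2 at 0 °C gives, by anti bromoetherification through a boat, the bridged ether (5R)-5-[(1S,2S,4R)-2-bromo-1-methyl-7-oxabicyclo[2.2.1]heptan-4-yl]-4,4,5-trimethylcyclopent-2-en-1-one F2. TiCl4 in CH2Cl2 at −78 °C then ionises the C3–O bond with anchimeric help from the anti C2 bromine, and chloride opens the bromonium at the tertiary carbon with overall retention. The fallback comes back to the route at 16.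

Step 9. The HBr addition may stop at the kinetic trans adduct, or the acid may damage the tertiary alcohol before equilibrium is reached. The fallback sets the C10 center with a bulky nucleophile and inverts it, and sets out from 16. Conjugate borylation (B2pin2, CuCl and NaOt-Bu in catalytic amounts, MeOH, THF) anti to the C7 carbinol substituent gives (2R,4R)-2-[(1R,3S,4S)-3-bromo-4-chloro-1-hydroxy-4-methylcyclohexyl]-2,3,3-trimethyl-4-(4,4,5,5-tetramethyl-1,3,2-dioxaborolan-2-yl)cyclopentan-1-one F3. Luche reduction as in step 9 gives (1R,2S,4R)-2-[(1R,3S,4S)-3-bromo-4-chloro-1-hydroxy-4-methylcyclohexyl]-2,3,3-trimethyl-4-(4,4,5,5-tetramethyl-1,3,2-dioxaborolan-2-yl)cyclopentan-1-ol F4. Boronate formation with 3,5-(CF3)2C6H3Li (3 equiv) and bromination with NBS then replace boron by bromine with inversion. The fallback comes back to the route at 18.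

**Further compounds**

F1 | step 7 | (2R,4E)-2-[(1R)-1-hydroxy-4-methylcyclohex-3-en-1-yl]-N-methoxy-N,2,3,3-tetramethylhex-4-enamide | C/C=C/C(C)(C)[C@@](C)(C(=O)N(C)OC)[C@@]1(O)CCC(C)=CC1
F2 | step 8 | (5R)-5-[(1S,2S,4R)-2-bromo-1-methyl-7-oxabicyclo[2.2.1]heptan-4-yl]-4,4,5-trimethylcyclopent-2-en-1-one | CC1(C)C=CC(=O)[C@@]1(C)[C@@]2(O3)CC[C@@]3(C)[C@@H](Br)C2
F3 | step 9 | (2R,4R)-2-[(1R,3S,4S)-3-bromo-4-chloro-1-hydroxy-4-methylcyclohexyl]-2,3,3-trimethyl-4-(4,4,5,5-tetramethyl-1,3,2-dioxaborolan-2-yl)cyclopentan-1-one | CC1(C)[C@H](B2OC(C)(C)C(C)(C)O2)CC(=O)[C@@]1(C)[C@@]1(O)CC[C@](C)(Cl)[C@@H](Br)C1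
F4 | step 9 | (1R,2S,4R)-2-[(1R,3S,4S)-3-bromo-4-chloro-1-hydroxy-4-methylcyclohexyl]-2,3,3-trimethyl-4-(4,4,5,5-tetramethyl-1,3,2-dioxaborolan-2-yl)cyclopentan-1-ol | CC1(C)[C@H](B2OC(C)(C)C(C)(C)O2)C[C@@H](O)[C@@]1(C)[C@@]1(O)CC[C@](C)(Cl)[C@@H](Br)C1
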